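The leftover we watch here is reagent, not substrate.

| flask | left-handed substrate | right-handed substrate | solid reagent | free catalyst | remark | time |
|---|---|---|---|---|---|---|
| zeta | 1 M | 1 M | 1.7 M | 100 mM | run made earlier |  |
| epsilon | 1 M | 1 M | 2.6 M | 100 mM | run made earlier |  |
| amber | 1.0 M | 1.0 M | 1.20 M | 100 mM |  | 3.0 d |
| ochre | 1.0 M | 1.0 M | 1.20 M | 100 mM |  | 12 d |

| run | time / d | right-handed substrate / % | left-handed substrate / % |
|---|---|---|---|
| zeta | 0.250 | 50.2 | 40.1 |
| zeta | 0.833 | 49.2 | 20.8 |
| zeta | 1.25 | 50.0 | 13.7 |
| zeta | 2.00 | 47.5 | 7.4 |
| zeta | 3.00 | 48.1 | 3.6 |
| epsilon | 0.250 | 50.5 | 40.3 |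
| epsilon | 0.417 | 50.5 | 33.6 |
| epsilon | 0.833 | 49.7 | 21.3 |
| epsilon | 1.67 | 49.1 | 9.5 |
| epsilon | 3.00 | 48.7 | 4.2 |

(each reading ± 0.5 percentage points)

1. which of the two ends with the higher excess of right-handed substrate over left-handed substrate among what is left of the two ("neither" if they lie within 2 percentage points) (amber / ochre / neither)
2. excess of right-handed substrate over left-handed substrate among what is left of the two at the end, amber
3. excess of right-handed substrate over left-handed substrate among what is left of the two at the end, ochre

- free catalyst is single-handed; left-handed substrate and right-handed substrate are mirror images of each other, charged as a racemate, each of them at the stated concentration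
- solid, in amounts per volume of the solution: solid reagent
- at the start none of the solid reagent is in solution
- an excess is below zero if the other one leads

We take the settings in turn, starting with the solid reagent. Define the reserve as the reagent charged, solid and dissolved together, less what the two substrates have consumed, as a fraction of the two substrates charged. Zeta's last reading leaves a reserve of 36.7%, and epsilon's leaves 82.9%, yet their left-handed readings match within the scatter. So, as far as these readings show, a reserve down to zeta's costs no pace.

Amber charges 60.0%, which is 10.0% above the left-handed share. On zeta's pace its reserve would be 23.7% at 1.25 d and 11.7% at 3.00 d, under anything yet tried. We assume that below zeta's reserve the pseudo-first-order pace falls in proportion to the reserve, which gives a mean factor of 0.482. Zeta's logarithmic fall of left-handed substrate over that stretch is 1.34. Our reckoning therefore leaves 7.19% left-handed substrate in amber, an excess of 74.0%.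

Time comes next. Zeta's fall per logarithm of time is 1.53, so the pace fades in zeta while its reserve is still 36.7% or more. Scaling this by amber's reserve at its end, ochre keeps 2.67%, an excess of 89.5%. Free catalyst is charged alike in zeta and epsilon, so these readings do not show how the pace goes with its charge, though the fade in zeta may carry a loss of catalyst, which we cannot tell from other causes by these readings.

The forecast names ochre, with 84% (78% to 87%) for amber and 98% (92% to 100%) for ochre, on the ground “Reagent suffices, though depletion of the solid could slow the tail”. Our two numbers stand lower than these.

    coupling partner + free catalyst + left-handed substrate → free catalyst + left-handed product (k = 9.30 × 10⁻⁴ /M²/s)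
    coupling partner + free catalyst + right-handed substrate → free catalyst + right-handed product (k = 1.30 × 10⁻⁵ /M²/s)
    2 free catalyst → spent catalyst (k = 1.60 × 10⁻⁴ /M/s)
    solid reagent ⇌ coupling partner, rate k4*(cs4 - [coupling partner]) while solid is left; crystals form when [coupling partner] > cs4 (solubility = 0.670 M, k = 3.80 × 10⁻⁵ /s)
    left-handed product ⇌ right-handed product (k = 3.50 × 10⁻⁵ /s)

Amber ends at 76.9% and ochre at 90.1%, so ochre leads. In amber the solid reagent stands at 0% by 1.50 d, and at 3.00 d the reserve is 14.9%, less than zeta's 36.7%. Over the same run, the left-handed step's use of coupling partner against the right-handed step's drops from 50 times at 0.379 d to 9.4 times at 3.00 d. The neighbour of amber with 0.40 M free catalyst has a reserve of 13.0% at 3.00 d, also less than zeta's, and its excess is 82.5%.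

(The data stem from a simulated flask from invented constants.)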